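Readings and results stem from a simulated flask for an exercise.

In this flask the left-handed substrate stands at 43.3 % of the pair after 40.0 h, less than the 49.8 % of the right-handed substrate, so you are watching a kinetic resolution under the single-handed free catalyst.

| flask | left-handed substrate | right-handed substrate | gas | free catalyst | remark | time |
|---|---|---|---|---|---|---|
| epsilon | 1.5 M | 1.5 M | 71 mM (held) | 20 mM | the very flask that is asked about, followed so far |  |
| flask | 1.5 M | 1.5 M | 71 mM (held) | 20 mM |  | 10 d |

epsilon run (percent of the left-handed substrate and right-handed substrate together charged)

| time / h | left-handed substrate / % | right-handed substrate / % |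
|---|---|---|
| 3.00 | 50.1 | 49.8 |
| 6.00 | 49.0 | 49.9 |
| 10.0 | 48.5 | 50.2 |
| 15.0 | 46.5 | 50.2 |
| 25.0 | 44.9 | 50.3 |
| 40.0 | 43.3 | 49.8 |

(scatter of a reading: 0.5 percentage points)

- free catalyst is single-handed; left-handed substrate and right-handed substrate are mirror images of each other, charged as a racemate, each of them at the stated concentration
- the numbers in the tables scatter by 0.5 percentage points (one standard deviation)
- at the start none of the gas is in solution
- an excess is below zero if the other one leads

* part of the left-handed substrate and right-handed substrate charged together that has reacted at 10 d
* excess of left-handed product over right-handed product in the product at 10 d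
* excess of right-handed substrate over left-handed substrate among what is left of the two at 10 d

Fold the readings, the times and the racemic charge into one number, the depletion number: the logarithm of the fall of the left-handed substrate so far, stretched by the asked time over the time read, which says how many e-foldings of its own charge that substrate passes through if it decays pseudo-first-order under a catalyst that keeps working. My reckoning gives 0.863, so a fraction 42.2 % of the left-handed charge survives; with the right-handed substrate untouched, you read 28.9 % reacted and a substrate excess of 40.6 %. The test is to read the number again at 25.0 h, which gives 1.03, more than 0.863, a spread I accept as the number's uncertainty. One number is not enough for the product excess, though: the right-handed readings show no loss beyond the scatter of 0.5 percentage points, so I can say that it is high and no more.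

The forecast instead gives 14 % reacted (range 10 % to 27 %), a product excess of 94 % and a substrate excess of 15.3 %, reading the slowing thus: “That hints at catalyst death or product inhibition”.

The flask gives 32.0 % reacted, a product excess of 92.0 % and a substrate excess of 42.5 %, with 39 % of the left-handed charge left unbound against the 42.2 % from the number.

    2 partner → self-condensation product (k = 0.0890 L mol⁻¹ h⁻¹)
    free catalyst + right-handed substrate ⇌ catalyst intermediate B (K = 1.40 L mol⁻¹, k = 20.0 L mol⁻¹ h⁻¹)
    free catalyst + left-handed substrate ⇌ catalyst intermediate A (K = 0.590 L mol⁻¹, k = 240 L mol⁻¹ h⁻¹)
    partner + catalyst intermediate A → free catalyst + left-handed product (k = 25.0 L mol⁻¹ h⁻¹)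
    gas ⇌ partner, rate k5*(csat - [partner]) (kL = 0.330 h⁻¹)
    2 free catalyst → spent catalyst (k = 0.500 L mol⁻¹ h⁻¹)
    partner + catalyst intermediate B → free catalyst + right-handed product (k = 0.290 L mol⁻¹ h⁻¹)

The path from partner + catalyst intermediate A to free catalyst + left-handed product has 27 % of its turnover behind it after 2.00 d and half by 3.96 d, well before the asked 10 d, while spent catalyst reaches 26.8 % of the catalyst at 10.0 d. Scaling the depletion number by the catalyst charged, the neighbour flask with 0.0080 M of free catalyst should keep 70.8 % of its left-handed charge, and it keeps 65 %.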